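**Plan**

Atoms are numbered as in labdane (C1–C20).

- **Cuts:** the coumarate C–O bond and its Z C=C; C13=C16 and C14=C15 (diene from an alkyne and ethylene); C8–C17; C9–C11; C8=C9 (ring B); C7–C8; C4–C5 (ring A); C5=C6 and C6–C7; C4=C18; C1–C10.
- **Forward order:** the C10 quaternary centre is made first, then the acyclic C18=C4 ketene dithioacetal / C5 allylsilane, ring A by anodic closure, a four-carbon arm on C5, ring B by aldol condensation onto the C9 aldehyde, the C9 side chain, the C8 carbinol, the diene and last the ester.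
- **Enabling feature:** C4 carries a methyl group and the oxidised carbon C18 and is bonded to C5, whose neighbour C6 is a vinyl carbon after closure. This is the pattern left when the radical cation of a C18=C4 donor alkene is captured at C4 by an allylsilane through C5, so ring A (C10, C1–C5) can close on an open chain.
- **Stereochemistry:** C10 comes from esterase desymmetrisation of a malonate; C4 and C5 from the chair of the anodic closure; C9 from axial conjugate addition anti to the C10 methyl; C8 from equatorial methyl addition to the 8-ketone; the Z-alkene from a Still–Gennari olefination.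

Key step: step 11

Remark: the esterase is assumed to cleave the ester group that gives the (R)-half-ester 4; if the (S)-half-ester formed, the same route would hold with the two carboxyl arms elaborated in the reverse order.

**Route**

Step 1
Reactants: 1 dimethyl 2-methylmalonate; 2 2-(3-chloropropyl)-2-methyl-1,3-dioxolane
Product: 3 dimethyl 2-methyl-2-[3-(2-methyl-1,3-dioxolan-2-yl)propyl]malonate
Conditions: NaH, DMF, 0 °C; then 2, NaI (cat.), 80 °C
Reagents that add atoms: none
Why: Malonate alkylation (SN2 of the sodium enolate on the primary chloride, helped by iodide exchange) joins C10 to C1 and cannot over-alkylate because the product has no acidic C–H.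

Step 2
Reactants: 3 dimethyl 2-methyl-2-[3-(2-methyl-1,3-dioxolan-2-yl)propyl]malonate
Product: 4 (2R)-3-methoxy-2-methyl-2-[3-(2-methyl-1,3-dioxolan-2-yl)propyl]-3-oxopropanoic acid
Conditions: pig liver esterase, 0.3 M phosphate buffer pH 7.5, DMSO (10 vol%), 25 °C; then pH 3 at 0 °C, EtOAc extraction
Reagents that add atoms: water, SMILES O
Why: Esterase desymmetrisation (hydrolysis of one of two enantiotopic ester groups of a 2,2-disubstituted malonate) creates the C10 stereocentre and stops at the half-ester, whose enantiomeric purity can if necessary be raised by crystallising a salt with a chiral amine.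

Step 3
Reactants: 4 (R)-half-ester
Product: 5 methyl (2R)-2-(hydroxymethyl)-2-methyl-5-(2-methyl-1,3-dioxolan-2-yl)pentanoate
Conditions: BH3·SMe2, THF, 0 °C → rt; MeOH quench
Reagents that add atoms: none
Why: Borane reduces the carboxylic acid chemoselectively (through the acyloxyborane) and leaves the methyl ester, the ketal and the quaternary centre untouched, so the acid arm becomes the future C5.

Step 4
Reactants: 5 hydroxy ester
Product: 6 methyl (2R)-2-formyl-2-methyl-5-(2-methyl-1,3-dioxolan-2-yl)pentanoate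
Conditions: (COCl)2, DMSO, CH2Cl2, −78 °C; Et3N, −78 °C → 0 °C
Reagents that add atoms: none
Why: Swern oxidation of the neopentyl primary alcohol gives an aldehyde that cannot enolise or epimerise because its α-carbon is quaternary.

Step 5
Reactants: 6 aldehyde ester
Product: 7 methyl (2R,3E)-4-iodo-2-methyl-2-[3-(2-methyl-1,3-dioxolan-2-yl)propyl]but-3-enoate
Conditions: CrCl2, CHI3, THF, 0 °C → rt
Reagents that add atoms: iodoform, SMILES IC(I)I
Why: Takai olefination (geminal dichromium reagent from CHI3 and CrCl2) converts the hindered aldehyde into the (E)-vinyl iodide and adds C6.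

Step 6
Reactants: 7 vinyl iodide ester
Product: 8 (2R,3E)-4-iodo-2-methyl-2-[3-(2-methyl-1,3-dioxolan-2-yl)propyl]but-3-en-1-ol
Conditions: i-Bu2AlH, CH2Cl2, −78 °C → 0 °C; Rochelle salt work-up
Reagents that add atoms: none
Why: Hydride reduction of the methyl ester to the primary alcohol (the future C9) at low temperature, where the vinyl iodide and the ketal are inert.

Step 7
Reactants: 8 iodo alcohol
Product: 9 tert-butyl{[(2R,3E)-4-iodo-2-methyl-2-[3-(2-methyl-1,3-dioxolan-2-yl)propyl]but-3-en-1-yl]oxy}diphenylsilane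
Conditions: t-BuPh2SiCl, imidazole, DMF, rt
Reagents that add atoms: tert-butyl(chloro)diphenylsilane, SMILES CC(C)(C)[Si](Cl)(c1ccccc1)c1ccccc1
Why: Silylation of the primary alcohol with a bulky, acid-stable group that should survive the ketal hydrolysis and the electrolysis and makes the C9 arm the larger substituent on C10.

Step 8
Reactants: 9 silyl ether vinyl iodide
Product: 10 tert-butyl{[(2R,3E)-2-methyl-2-[3-(2-methyl-1,3-dioxolan-2-yl)propyl]-5-(trimethylsilyl)pent-3-en-1-yl]oxy}diphenylsilane
Conditions: Me3SiCH2MgCl, Pd(PPh3)4 (5 mol%), THF, rt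
Reagents that add atoms: (trimethylsilyl)methylmagnesium chloride, SMILES C[Si](C)(C)C[Mg]Cl
Why: Kumada coupling of the vinyl iodide with the silylmethyl Grignard reagent at zerovalent palladium proceeds with retention of alkene geometry and gives the (E)-allylsilane, adding C7.

Step 9
Reactants: 10 allylsilane ketal
Product: 11 (6R,7E)-6-{[tert-butyl(diphenyl)silyl]oxymethyl}-6-methyl-9-(trimethylsilyl)non-7-en-2-one
Conditions: pyridinium p-toluenesulfonate (cat.), acetone/H2O 10:1, 50 °C
Reagents that add atoms: water, SMILES O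
Why: Mild acid-catalysed ketal hydrolysis frees the methyl ketone under conditions too weak to protodesilylate the allylsilane or cleave the silyl ether.

Step 10
Reactants: 11 methyl ketone
Product: 12 tert-butyl{[(2R,3E)-2-[4-(1,3-dithian-2-ylidene)pentyl]-2-methyl-5-(trimethylsilyl)pent-3-en-1-yl]oxy}diphenylsilane
Conditions: 2-(trimethylsilyl)-1,3-dithiane, n-BuLi, THF, −78 °C → 0 °C; then 11, −78 °C → rt
Reagents that add atoms: 2-(trimethylsilyl)-1,3-dithiane, SMILES C[Si](C)(C)C1SCCCS1
Why: Peterson olefination: the lithiated silyl dithiane adds to the ketone and elimination of lithium trimethylsilanolate gives the ketene dithioacetal, installing C18; the symmetric dithiane leaves no alkene isomerism at C4=C18.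

Step 11
Reactants: 12 ketene dithioacetal allylsilane
Product: 13 tert-butyl{[(1R,2S,3S)-2-ethenyl-3-(2-methoxy-1,3-dithian-2-yl)-1,3-dimethylcyclohexyl]methoxy}diphenylsilane
Conditions: undivided cell, reticulated vitreous carbon anode, Pt cathode, constant current (about 2.2 F/mol), LiClO4 (0.1 M), 2,6-lutidine, MeOH/THF 3:7, rt
Reagents that add atoms: methanol, SMILES CO
Why: Anodic oxidation removes one electron from the ketene dithioacetal, the group with the lowest oxidation potential; the radical cation is electrophilic at C4 and is attacked there by C5 of the allylsilane, the β-silyl cation loses its silyl group to methanol to leave the C5 vinyl group, and a second electron transfer followed by methanol capture turns C18 into the 2-methoxy-1,3-dithiane. The closest known reaction type is the intramolecular anodic olefin coupling of enol ether and ketene dithioacetal radical cations with allylsilanes, which is established for six-membered rings and for quaternary carbons. Ring A closes in a 6-exo mode (both π bonds exocyclic to the new ring) through a chair. C4 is controlled by the planar dithianylidene unit, which must stay perpendicular to the forming C4–C5 bond: in the axial site one sulfur would be pushed into the axial C10 substituent, so C18 goes equatorial and the C19 methyl axial. C5 is controlled by C10: the alkene arm sits equatorial, and the chair with the siloxymethyl group equatorial and the C10 methyl axial puts the new vinyl group trans to C9. The step needs chemoselective oxidation (secured by the large gap between the oxidation potentials of the dithioacetal and the allylsilane) and these two facial choices, of which the C5/C10 one rests only on the larger size of the siloxymethyl group and is the weaker.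

Step 12
Reactants: 13 ring A orthothioester
Product: 14 methyl (1S,2S,3R)-3-{[tert-butyl(diphenyl)silyl]oxymethyl}-2-ethenyl-1,3-dimethylcyclohexane-1-carboxylate
Conditions: MeI, CaCO3, MeCN/H2O 9:1, 40 °C
Reagents that add atoms: water, SMILES O
Why: S-Alkylative hydrolysis of the mixed S,S,O-orthoester: methylation makes sulfur a leaving group, water adds to the stabilised cation and loss of thiolate gives the methyl ester, which removes sulfur before the palladium, ruthenium and ozone steps.

Step 13
Reactants: 14 vinyl ester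
Product: 16 methyl (1S,2S,3R)-2-(but-3-en-1-yl)-3-{[tert-butyl(diphenyl)silyl]oxymethyl}-1,3-dimethylcyclohexane-1-carboxylate, via alkylborane 15 (not isolated)
Conditions: 9-BBN, THF, rt → 50 °C; then vinyl bromide, PdCl2(dppf) (5 mol%), K3PO4 (aq), DMF, 50 °C
Reagents that add atoms: 9-borabicyclo[3.3.1]nonane (kept in 15 only), SMILES [BH]1C2CCCC1CCC2; vinyl bromide, SMILES C=CBr
Why: Hydroboration puts boron on the terminal carbon C7 of the only alkene, and B-alkyl Suzuki–Miyaura coupling with vinyl bromide then forms C7–C8 and brings in the carbon that becomes the C17 aldehyde.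

Step 14
Reactants: 16 butenyl ester
Product: 18 methyl (1S,2S,3R)-3-{[tert-butyl(diphenyl)silyl]oxymethyl}-2-(4-hydroxybutyl)-1,3-dimethylcyclohexane-1-carboxylate, via alkylborane 17 (not isolated)
Conditions: 9-BBN, THF, rt; then NaOH (aq), H2O2, 0 °C → rt
Reagents that add atoms: 9-borabicyclo[3.3.1]nonane (kept in 17 only), SMILES [BH]1C2CCCC1CCC2; hydrogen peroxide, SMILES OO
Why: Anti-Markovnikov hydroboration–oxidation of the terminal alkene gives the primary alcohol on C17.

Step 15
Reactants: 18 silyl ether alcohol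
Product: 19 methyl (1S,2S,3R)-2-(4-hydroxybutyl)-3-(hydroxymethyl)-1,3-dimethylcyclohexane-1-carboxylate
Conditions: Bu4NF, AcOH (1:1), THF, rt
Reagents that add atoms: none
Why: Fluoride cleavage of the silyl ether, buffered with acetic acid so that no alkoxide is formed near the C18 ester.

Step 16
Reactants: 19 diol
Product: 20 methyl (1S,2S,3R)-3-formyl-1,3-dimethyl-2-(4-oxobutyl)cyclohexane-1-carboxylate
Conditions: (COCl)2, DMSO, CH2Cl2, −78 °C; Et3N, −78 °C → 0 °C
Reagents that add atoms: none
Why: Double Swern oxidation gives the dialdehyde, in which the C9 aldehyde sits on the quaternary C10 and cannot enolise.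

Step 17
Reactants: 20 dialdehyde
Product: 22 trans-fused enal (4S,5S,10S) with the C8=C9 alkene carrying the C17 formyl group on C8 and the C18 methyl ester, via aldol 21 (not isolated)
Conditions: dibenzylammonium trifluoroacetate (20 mol%), benzene, 50 °C
Reagents that add atoms: none
Why: Amine-salt-catalysed intramolecular aldol condensation: only the C17 aldehyde can form an enamine, its α-carbon C8 attacks the non-enolisable C9 aldehyde (6-enolexo closure of ring B) and E1cB loss of water gives the conjugated enal; the trans ring fusion follows from the C5/C10 configuration already present.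

Step 18
Reactants: 22 enal
Product: 23 silyl enol ether (4S,5S,9R,10S) with the 4-(trimethylsilyl)but-3-ynyl chain on C9 and C8=C17H–OSiMe3 (E/Z mixture)
Conditions: [4-(trimethylsilyl)but-3-yn-1-yl]magnesium bromide, CuBr·SMe2 (10 mol%), Me3SiCl, HMPA, THF, −78 °C; Et3N, cold NaHCO3 work-up
Reagents that add atoms: [4-(trimethylsilyl)but-3-yn-1-yl]magnesium bromide, SMILES C[Si](C)(C)C#CCC[Mg]Br; chlorotrimethylsilane, SMILES C[Si](C)(C)Cl
Why: Copper-catalysed, chlorosilane-accelerated conjugate addition of the Grignard reagent to the enal; the nucleophile attacks C9 axially on the face anti to the pseudoaxial C10 methyl (as in cuprate additions to trans-fused decal-1-en-3-ones with an angular methyl), which sets C9, and the enolate is trapped on oxygen.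

Step 19
Reactants: 23 silyl enol ether
Product: 25 8-ketone (4S,5S,9R,10R) with the 4-(trimethylsilyl)but-3-ynyl chain on C9 and the C18 methyl ester, via ozonide 24 (not isolated)
Conditions: O3, CH2Cl2, −78 °C, to the end-point of Sudan Red 7B; then Me2S, −78 °C → rt
Reagents that add atoms: ozone, SMILES [O-][O+]=O
Why: Ozonolysis of the electron-rich silyl enol ether C8=C17 with reductive work-up excises C17 and leaves the C8 ketone under neutral conditions that do not touch C9, while the much less reactive silyl alkyne survives when ozone is dosed to an indicator end-point.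

Step 20
Reactants: 25 8-ketone
Product: 26 tertiary alcohol (4S,5S,8R,9R,10R) with C17 methyl and hydroxyl on C8
Conditions: MeLi, CeCl3 (anhydrous), THF, −78 °C
Reagents that add atoms: methyllithium, SMILES [Li]C
Why: 1,2-Addition of the weakly basic organocerium reagent: axial approach is blocked by the syn-axial C10 methyl, so the methyl group enters equatorially and the hydroxyl ends axial and syn to C20 as required, while the low basicity protects the epimerisable C9.

Step 21
Reactants: 26 silyl alkyne
Product: 27 terminal alkyne (4S,5S,8R,9R,10R)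
Conditions: K2CO3 (cat.), MeOH, rt
Reagents that add atoms: none
Why: Base-catalysed methanolysis of the alkynyl C–Si bond frees the terminal alkyne without affecting the hindered ester or the tertiary alcohol.

Step 22
Reactants: 27 terminal alkyne
Product: 28 methyl (4S,5S,8R,9R,10R)-8-hydroxylabda-13(16),14-dien-18-oate
Conditions: ethylene (1 atm), second-generation Grubbs catalyst (5 mol%), toluene, 60 °C
Reagents that add atoms: ethylene, SMILES C=C
Why: Cross enyne metathesis of a terminal alkyne with ethylene: the ruthenium carbene adds across the alkyne and is released by ethylene, giving the 2-substituted buta-1,3-diene (C13=C16 and C14=C15) with no by-product.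

Step 23
Reactants: 28 diene ester
Product: 29 (4S,5S,8R,9R,10R)-labda-13(16),14-diene-8,18-diol
Conditions: LiAlH4, THF, 0 °C → 50 °C; Fieser work-up
Reagents that add atoms: none
Why: Hydride reduction of the hindered C18 methyl ester to the primary alcohol; the unactivated diene and the tertiary alcohol do not react.

Step 24
Reactants: 29 diene diol; 30 [bis(2,2,2-trifluoroethoxy)phosphoryl]acetic acid
Product: 31 C18 [bis(2,2,2-trifluoroethoxy)phosphoryl]acetate of diol 29
Conditions: N,N'-dicyclohexylcarbodiimide, 4-(dimethylamino)pyridine (cat.), CH2Cl2, 0 °C → rt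
Reagents that add atoms: none
Why: Steglich esterification acylates only the primary C18 hydroxyl, the tertiary C8 hydroxyl being inert under these conditions.

Step 25
Reactants: 31 phosphonoacetate; 32 4-(tert-butyldimethylsilyloxy)benzaldehyde
Product: 33 C18 (2Z)-3-[4-(tert-butyldimethylsilyloxy)phenyl]prop-2-enoate of diol 29
Conditions: KN(SiMe3)2 (1.05 equiv), 18-crown-6, THF, −78 °C; then 32, −78 °C, in the dark
Reagents that add atoms: none
Why: Still–Gennari variant of the Horner–Wadsworth–Emmons reaction: the electron-poor bis(trifluoroethyl) phosphonate eliminates fast from the kinetically formed adduct and gives the (Z)-cinnamate, and one equivalent of base deprotonates the phosphonate and not the far less acidic tertiary alcohol.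

Step 26
Reactants: 33 silyl-protected ester
Product: 34 [(4S,5S,8R,9R,10R)-8-hydroxylabda-13(16),14-dien-18-yl] (2Z)-3-(4-hydroxyphenyl)prop-2-enoate (CNP0197278.4)
Conditions: Bu4NF, AcOH (1:1), THF, 0 °C, amber glass
Reagents that add atoms: none
Why: Fluoride cleavage of the aryl silyl ether, buffered with acetic acid so that no phenoxide is formed that could ease Z-to-E isomerisation.

**Compound list**

1 | dimethyl 2-methylmalonate | COC(=O)C(C)C(=O)OC | starting material
2 | 2-(3-chloropropyl)-2-methyl-1,3-dioxolane | CC1(CCCCl)OCCO1 | starting material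
3 | dimethyl 2-methyl-2-[3-(2-methyl-1,3-dioxolan-2-yl)propyl]malonate | CC1(CCCC(C)(C(=O)OC)C(=O)OC)OCCO1 | intermediate
4 | (2R)-3-methoxy-2-methyl-2-[3-(2-methyl-1,3-dioxolan-2-yl)propyl]-3-oxopropanoic acid | CC1(CCC[C@@](C)(C(=O)OC)C(=O)O)OCCO1 | intermediate
5 | methyl (2R)-2-(hydroxymethyl)-2-methyl-5-(2-methyl-1,3-dioxolan-2-yl)pentanoate | CC1(CCC[C@@](C)(C(=O)OC)CO)OCCO1 | intermediate
6 | methyl (2R)-2-formyl-2-methyl-5-(2-methyl-1,3-dioxolan-2-yl)pentanoate | CC1(CCC[C@@](C)(C(=O)OC)C=O)OCCO1 | intermediate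
7 | methyl (2R,3E)-4-iodo-2-methyl-2-[3-(2-methyl-1,3-dioxolan-2-yl)propyl]but-3-enoate | CC1(CCC[C@@](C)(C(=O)OC)/C=C/I)OCCO1 | intermediate
8 | (2R,3E)-4-iodo-2-methyl-2-[3-(2-methyl-1,3-dioxolan-2-yl)propyl]but-3-en-1-ol | CC1(CCC[C@@](C)(CO)/C=C/I)OCCO1 | intermediate
9 | tert-butyl{[(2R,3E)-4-iodo-2-methyl-2-[3-(2-methyl-1,3-dioxolan-2-yl)propyl]but-3-en-1-yl]oxy}diphenylsilane | CC1(CCC[C@@](C)(CO[Si](c2ccccc2)(c2ccccc2)C(C)(C)C)/C=C/I)OCCO1 | intermediate
10 | tert-butyl{[(2R,3E)-2-methyl-2-[3-(2-methyl-1,3-dioxolan-2-yl)propyl]-5-(trimethylsilyl)pent-3-en-1-yl]oxy}diphenylsilane | CC1(CCC[C@@](C)(CO[Si](c2ccccc2)(c2ccccc2)C(C)(C)C)/C=C/C[Si](C)(C)C)OCCO1 | intermediate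
11 | (6R,7E)-6-{[tert-butyl(diphenyl)silyl]oxymethyl}-6-methyl-9-(trimethylsilyl)non-7-en-2-one | CC(=O)CCC[C@@](C)(CO[Si](c1ccccc1)(c1ccccc1)C(C)(C)C)/C=C/C[Si](C)(C)C | intermediate
12 | tert-butyl{[(2R,3E)-2-[4-(1,3-dithian-2-ylidene)pentyl]-2-methyl-5-(trimethylsilyl)pent-3-en-1-yl]oxy}diphenylsilane (key-step precursor) | CC(CCC[C@@](C)(CO[Si](c1ccccc1)(c1ccccc1)C(C)(C)C)/C=C/C[Si](C)(C)C)=C1SCCCS1 | intermediate
13 | tert-butyl{[(1R,2S,3S)-2-ethenyl-3-(2-methoxy-1,3-dithian-2-yl)-1,3-dimethylcyclohexyl]methoxy}diphenylsilane (key-step product) | C[C@@]1(CO[Si](c2ccccc2)(c2ccccc2)C(C)(C)C)CCC[C@](C)(C2(OC)SCCCS2)[C@H]1C=C | intermediate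
14 | methyl (1S,2S,3R)-3-{[tert-butyl(diphenyl)silyl]oxymethyl}-2-ethenyl-1,3-dimethylcyclohexane-1-carboxylate | C[C@@]1(CO[Si](c2ccccc2)(c2ccccc2)C(C)(C)C)CCC[C@](C)(C(=O)OC)[C@H]1C=C | intermediate
15 | B-alkyl-9-BBN adduct of 14 (boron on C7) | C[C@@]1(CO[Si](c2ccccc2)(c2ccccc2)C(C)(C)C)CCC[C@](C)(C(=O)OC)[C@H]1CCB1C2CCCC1CCC2 | intermediate (not isolated)
16 | methyl (1S,2S,3R)-2-(but-3-en-1-yl)-3-{[tert-butyl(diphenyl)silyl]oxymethyl}-1,3-dimethylcyclohexane-1-carboxylate | C[C@@]1(CO[Si](c2ccccc2)(c2ccccc2)C(C)(C)C)CCC[C@](C)(C(=O)OC)[C@H]1CCC=C | intermediate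
17 | B-alkyl-9-BBN adduct of 16 (boron on C17) | C[C@@]1(CO[Si](c2ccccc2)(c2ccccc2)C(C)(C)C)CCC[C@](C)(C(=O)OC)[C@H]1CCCCB1C2CCCC1CCC2 | intermediate (not isolated)
18 | methyl (1S,2S,3R)-3-{[tert-butyl(diphenyl)silyl]oxymethyl}-2-(4-hydroxybutyl)-1,3-dimethylcyclohexane-1-carboxylate | C[C@@]1(CO[Si](c2ccccc2)(c2ccccc2)C(C)(C)C)CCC[C@](C)(C(=O)OC)[C@H]1CCCCO | intermediate
19 | methyl (1S,2S,3R)-2-(4-hydroxybutyl)-3-(hydroxymethyl)-1,3-dimethylcyclohexane-1-carboxylate | C[C@@]1(CO)CCC[C@](C)(C(=O)OC)[C@H]1CCCCO | intermediate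
20 | methyl (1S,2S,3R)-3-formyl-1,3-dimethyl-2-(4-oxobutyl)cyclohexane-1-carboxylate | C[C@@]1(C=O)CCC[C@](C)(C(=O)OC)[C@H]1CCCC=O | intermediate
21 | aldol adduct: trans-fused decalin with 9-hydroxyl, 8-formyl and C18 methyl ester (C8 and C9 epimer mixture) | C[C@@]12CCC[C@](C)(C(=O)OC)[C@H]1CCC(C=O)C2O | intermediate (not isolated)
22 | methyl (1S,4aS,8aS)-6-formyl-1,4a-dimethyl-1,2,3,4,4a,7,8,8a-octahydronaphthalene-1-carboxylate (enal; labdane 4S,5S,10S) | C[C@@]12CCC[C@](C)(C(=O)OC)[C@H]1CCC(C=O)=C2 | intermediate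
23 | silyl enol ether (4S,5S,9R,10S): C9 bears the 4-(trimethylsilyl)but-3-ynyl chain anti to C20, C8=C17H–OSiMe3, C18 methyl ester | C[Si](C)(C)C#CCC[C@@H]1[C@]2(C)CCC[C@](C)(C(=O)OC)[C@H]2CCC1=CO[Si](C)(C)C | intermediate
24 | ozonide of 23 (1,2,4-trioxolane spiro at C8) | C[Si](C)(C)C#CCC[C@@H]1[C@]2(C)CCC[C@](C)(C(=O)OC)[C@H]2CCC13OOC(O[Si](C)(C)C)O3 | intermediate (not isolated)
25 | 8-ketone (4S,5S,9R,10R) with the 4-(trimethylsilyl)but-3-ynyl chain on C9 and C18 methyl ester | C[Si](C)(C)C#CCC[C@@H]1[C@]2(C)CCC[C@](C)(C(=O)OC)[C@H]2CCC1=O | intermediate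
26 | tertiary alcohol (4S,5S,8R,9R,10R): 8-hydroxy-8-methyl, silyl alkyne chain, C18 methyl ester | C[Si](C)(C)C#CCC[C@@H]1[C@]2(C)CCC[C@](C)(C(=O)OC)[C@H]2CC[C@@]1(C)O | intermediate
27 | terminal alkyne (4S,5S,8R,9R,10R): 9-(but-3-ynyl), 8-hydroxy-8-methyl, C18 methyl ester | C#CCC[C@@H]1[C@]2(C)CCC[C@](C)(C(=O)OC)[C@H]2CC[C@@]1(C)O | intermediate
28 | methyl (4S,5S,8R,9R,10R)-8-hydroxylabda-13(16),14-dien-18-oate | C=CC(=C)CC[C@@H]1[C@]2(C)CCC[C@](C)(C(=O)OC)[C@H]2CC[C@@]1(C)O | intermediate
29 | (4S,5S,8R,9R,10R)-labda-13(16),14-diene-8,18-diol | C=CC(=C)CC[C@@H]1[C@]2(C)CCC[C@](C)(CO)[C@H]2CC[C@@]1(C)O | intermediate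
30 | [bis(2,2,2-trifluoroethoxy)phosphoryl]acetic acid | OC(=O)CP(=O)(OCC(F)(F)F)OCC(F)(F)F | starting material
31 | (4S,5S,8R,9R,10R)-8-hydroxylabda-13(16),14-dien-18-yl [bis(2,2,2-trifluoroethoxy)phosphoryl]acetate | C=CC(=C)CC[C@@H]1[C@]2(C)CCC[C@](C)(COC(=O)CP(=O)(OCC(F)(F)F)OCC(F)(F)F)[C@H]2CC[C@@]1(C)O | intermediate
32 | 4-(tert-butyldimethylsilyloxy)benzaldehyde | O=Cc1ccc(O[Si](C)(C)C(C)(C)C)cc1 | starting material
33 | (4S,5S,8R,9R,10R)-8-hydroxylabda-13(16),14-dien-18-yl (2Z)-3-[4-(tert-butyldimethylsilyloxy)phenyl]prop-2-enoate | C=CC(=C)CC[C@@H]1[C@]2(C)CCC[C@](C)(COC(=O)/C=C\c3ccc(O[Si](C)(C)C(C)(C)C)cc3)[C@H]2CC[C@@]1(C)O | intermediate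
34 | (4S,5S,8R,9R,10R)-8-hydroxylabda-13(16),14-dien-18-yl (2Z)-3-(4-hydroxyphenyl)prop-2-enoate | C=CC(=C)CC[C@@H]1[C@]2(C)CCC[C@](C)(COC(=O)/C=C\c3ccc(O)cc3)[C@H]2CC[C@@]1(C)O | target

**Totals**

Total step count: 26. Longest linear sequence: 26 steps (1 → 34).

**Steps most likely to fail**

1. Step 11 (anodic closure of ring A). The ring closure may discriminate poorly between the two faces of the allylsilane, putting the vinyl group cis to C9, because methyl and siloxymethyl on C10 differ little in size. Methanol may also capture the radical cation before the ring closes. The C5 epimer would have to be removed by chromatography at 13 or 14. Fallback, from ketone 11 back to ester 14, by a two-electron cationic closure of the same C4–C5 bond: dimethylsulfonium methylide (Me3SI, n-BuLi, THF, 0 °C) converts 11 into the 2-methyl-2-alkyloxirane, epoxide F1 (both C4 epimers). Et2AlCl in CH2Cl2 at −78 °C opens the epoxide at the tertiary carbon C4 and the allylsilane closes ring A (epoxide-initiated Hosomi–Sakurai-type cyclisation), with the aluminium-bound oxymethyl arm equatorial, to give the C18 primary alcohol F2. Dess–Martin oxidation gives aldehyde F3, NaClO2/NaH2PO4/2-methylbut-2-ene gives acid F4, and Me3SiCHN2 in MeOH/toluene gives ester 14.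

2. Step 18 (conjugate addition at C9). Copper transfer to the neopentyl β-carbon may be slow, so that direct 1,2-addition of the Grignard reagent to the aldehyde takes over. Fallback, from enal 22 back to ketone 25, by a sigmatropic route: NaBH4/CeCl3·7H2O in MeOH reduces 22 to the allylic alcohol F5. Johnson–Claisen rearrangement (triethyl orthoacetate, cat. propionic acid, 140 °C) forms C9–C11 on the face anti to the C10 methyl and leaves an 8(17)-exocyclic methylene, giving ethyl ester F6. LiBH4 in THF reduces only the unhindered ethyl ester to the primary alcohol F7. PPh3, imidazole and iodine give the iodide F8. Lithium (trimethylsilyl)acetylide in THF/DMPU displaces iodide to give the silyl alkyne F9. OsO4 (cat.)/NaIO4 cleaves the exocyclic alkene to ketone 25.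

3. Step 20 (methyl addition at C8). The methyl group may be delivered from the axial face, or the reagent may deprotonate next to the ketone with loss of the C9 configuration. Fallback, from ketone 25 back to diol 29, by reversible ylide addition and hydride opening: dimethyloxosulfonium methylide (Me3S(O)I, NaH, DMSO, rt), whose reversible addition gives the equatorial C–C bond, forms the spiro-epoxide F10 with the oxygen axial. LiAlH4 in THF opens the epoxide at its methylene carbon and reduces the C18 ester in the same operation to give the silyl alkyne diol F11. K2CO3 in MeOH gives the terminal alkyne diol F12, and ethylene with the second-generation Grubbs catalyst, as in step 22, gives 29.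

**Further compounds**

F1 | step 11 | tert-butyl{[(2R,3E)-2-methyl-2-[3-(2-methyloxiran-2-yl)propyl]-5-(trimethylsilyl)pent-3-en-1-yl]oxy}diphenylsilane (epoxide epimers) | CC1(CCC[C@@](C)(CO[Si](c2ccccc2)(c2ccccc2)C(C)(C)C)/C=C/C[Si](C)(C)C)CO1
F2 | step 11 | [(1S,2R,3R)-3-{[tert-butyl(diphenyl)silyl]oxymethyl}-2-ethenyl-1,3-dimethylcyclohexyl]methanol | C[C@@]1(CO[Si](c2ccccc2)(c2ccccc2)C(C)(C)C)CCC[C@](C)(CO)[C@H]1C=C
F3 | step 11 | (1S,2S,3R)-3-{[tert-butyl(diphenyl)silyl]oxymethyl}-2-ethenyl-1,3-dimethylcyclohexane-1-carbaldehyde | C[C@@]1(CO[Si](c2ccccc2)(c2ccccc2)C(C)(C)C)CCC[C@](C)(C=O)[C@H]1C=C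
F4 | step 11 | (1S,2S,3R)-3-{[tert-butyl(diphenyl)silyl]oxymethyl}-2-ethenyl-1,3-dimethylcyclohexane-1-carboxylic acid | C[C@@]1(CO[Si](c2ccccc2)(c2ccccc2)C(C)(C)C)CCC[C@](C)(C(=O)O)[C@H]1C=C
F5 | step 18 | allylic alcohol: methyl (1S,4aS,8aS)-6-(hydroxymethyl)-1,4a-dimethyl-1,2,3,4,4a,7,8,8a-octahydronaphthalene-1-carboxylate | C[C@@]12CCC[C@](C)(C(=O)OC)[C@H]1CCC(CO)=C2
F6 | step 18 | Claisen ester: trans-decalin with 8(17)-exocyclic methylene, C9 ethoxycarbonylmethyl group anti to C20 and C18 methyl ester | CCOC(=O)C[C@@H]1[C@]2(C)CCC[C@](C)(C(=O)OC)[C@H]2CCC1=C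
F7 | step 18 | primary alcohol: C9 2-hydroxyethyl analogue of F6 | OCC[C@@H]1[C@]2(C)CCC[C@](C)(C(=O)OC)[C@H]2CCC1=C
F8 | step 18 | iodide: C9 2-iodoethyl analogue of F6 | ICC[C@@H]1[C@]2(C)CCC[C@](C)(C(=O)OC)[C@H]2CCC1=C
F9 | step 18 | silyl alkyne: C9 4-(trimethylsilyl)but-3-ynyl group, 8(17)-exocyclic methylene, C18 methyl ester | C[Si](C)(C)C#CCC[C@@H]1[C@]2(C)CCC[C@](C)(C(=O)OC)[C@H]2CCC1=C
F10 | step 20 | spiro-epoxide at C8 (oxygen axial and syn to C20) of ketone 25 | C[Si](C)(C)C#CCC[C@@H]1[C@]2(C)CCC[C@](C)(C(=O)OC)[C@H]2CC[C@@]13OC3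
F11 | step 20 | silyl alkyne diol (4S,5S,8R,9R,10R): 8-hydroxy-8-methyl, C18 hydroxymethyl | C[Si](C)(C)C#CCC[C@@H]1[C@]2(C)CCC[C@](C)(CO)[C@H]2CC[C@@]1(C)O
F12 | step 20 | terminal alkyne diol (4S,5S,8R,9R,10R) | C#CCC[C@@H]1[C@]2(C)CCC[C@](C)(CO)[C@H]2CC[C@@]1(C)O
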